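The route cuts the aryl–carbonyl bond between C-1′ of the methoxylated ring A′ and its enone carbonyl. This divides the bichalcone into a complete diaryl-ether chalcone and a p-coumaroyl donor, the C6–C3 starter unit of chalcone biosynthesis. The key step exploits ring A′: C-1′ lies para to the C-4′ methoxy oxygen and ortho to the C-2′ oxygen, making it the only strongly nucleophilic CH of the aryl half. The precursor is therefore a 2,4-dimethoxyphenyl ether. Friedel–Crafts acylation forges the bond. In the same flask, BCl3 uses the new carbonyl as a chelating handle to cleave only the C-2′ methyl ether, plus both benzyl ethers, releasing the target.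

Key step: step 4

Remark: the target has no stereocentre, so the only stereochemical demand is the E geometry of both enone double bonds, and this is what the route controls.

Step 1
Reactants: 1 2,4-dimethoxyphenol; 2 4-fluorobenzaldehyde
Product: 3 4-(2,4-dimethoxyphenoxy)benzaldehyde
Conditions: K2CO3 (2 equiv), DMF, 120 °C, N2
Reagents that add atoms: none
Why: Nucleophilic aromatic substitution (SNAr), in which the para-formyl group activates the C–F bond towards the electron-rich phenoxide of 1, a standard entry to 4-aryloxybenzaldehydes.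

Step 2
Reactants: 3 4-(2,4-dimethoxyphenoxy)benzaldehyde; 4 1-[4-(benzyloxy)-2-hydroxyphenyl]ethanone (4′-benzyloxy-2′-hydroxyacetophenone)
Product: 5 (E)-1-[4-(benzyloxy)-2-hydroxyphenyl]-3-[4-(2,4-dimethoxyphenoxy)phenyl]prop-2-en-1-one
Conditions: KOH (50% aq., excess), EtOH, rt; then 1 M HCl, 0 °C
Reagents that add atoms: none
Why: Claisen–Schmidt condensation of a non-enolisable aldehyde with a 2′-hydroxyacetophenone, in which E1cB dehydration of the aldol should give the conjugated E-enone as the thermodynamic product while the benzyl, methyl and diaryl ethers are inert to cold alkali.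

Step 3
Reactants: 6 (E)-3-[4-(benzyloxy)phenyl]prop-2-enoic acid (4-benzyloxycinnamic acid)
Product: 7 (E)-3-[4-(benzyloxy)phenyl]prop-2-enoyl chloride
Conditions: (COCl)2 (1.5 equiv), cat. DMF, CH2Cl2, 0 °C → rt; evaporate, use crude
Reagents that add atoms: oxalyl chloride, O=C(Cl)C(=O)Cl
Why: Acid chloride formation through the Vilsmeier-type chloroiminium species from catalytic DMF is mild enough to leave the benzyl ether and the E-alkene untouched.

Step 4
Reactants: 5 (E)-1-[4-(benzyloxy)-2-hydroxyphenyl]-3-[4-(2,4-dimethoxyphenoxy)phenyl]prop-2-en-1-one; 7 (E)-3-[4-(benzyloxy)phenyl]prop-2-enoyl chloride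
Product: 9 rhuschalcone III, via dibenzyl dimethyl bichalcone 8 (not isolated)
Conditions: 7 (1.2 equiv), SnCl4 (3 equiv), CH2Cl2, −40 °C, slow addition of 5, → 0 °C; then C6HMe5 (8 equiv), BCl3 (10 equiv), −78 → 0 °C; 1 M HCl/THF work-up
Reagents that add atoms: none
Why: SnCl4 ionises 7 to the resonance-stabilised cinnamoyl cation, which is attacked by C-5 of the 2,4-dimethoxyphenoxy ring of 5 (the future C-1′) and rearomatises with loss of HCl to give 8, a Friedel–Crafts acylation of the kind long used to make chalcones from resorcinol dimethyl ethers and cinnamoyl chlorides. BCl3 then binds the new carbonyl and the flanking C-2′ methoxy oxygen in a six-membered chelate, so that chloride removes this methyl group only (ortho-carbonyl-selective BCl3 demethylation), while both aryl benzyl ethers ionise and their benzyl cations are trapped by the non-basic scavenger pentamethylbenzene (BCl3/pentamethylbenzene debenzylation, which spares the enones where hydrogenolysis would not). No ring is closed and no stereocentre is formed; both E double bonds are carried in intact and are the thermodynamic isomers. Site selectivity is secured by the substrate: the dimethoxyphenoxy ring is the only ring without a carbonyl substituent, C-5 is para to one methoxy group and ortho to the other, C-3 is flanked by two methoxy groups and C-6 is meta to both. The 2′-OH of 5 is tied up as a tin chelate with its own carbonyl and should escape O-acylation, and acylation should outrun conjugate arylation of the enones because 5 is added slowly to the preformed acylium complex at low temperature. The C-4′ methyl ether has no chelating neighbour and should survive BCl3 at or below 0 °C.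

Compound list
1 | 2,4-dimethoxyphenol | COc1ccc(O)c(OC)c1 | starting material
2 | 4-fluorobenzaldehyde | O=Cc1ccc(F)cc1 | starting material
3 | 4-(2,4-dimethoxyphenoxy)benzaldehyde | COc1ccc(Oc2ccc(C=O)cc2)c(OC)c1 | intermediate
4 | 1-[4-(benzyloxy)-2-hydroxyphenyl]ethanone | CC(=O)c1ccc(OCc2ccccc2)cc1O | starting material
5 | (E)-1-[4-(benzyloxy)-2-hydroxyphenyl]-3-[4-(2,4-dimethoxyphenoxy)phenyl]prop-2-en-1-one | COc1ccc(Oc2ccc(/C=C/C(=O)c3ccc(OCc4ccccc4)cc3O)cc2)c(OC)c1 | intermediate
6 | (E)-3-[4-(benzyloxy)phenyl]prop-2-enoic acid | OC(=O)/C=C/c1ccc(OCc2ccccc2)cc1 | starting material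
7 | (E)-3-[4-(benzyloxy)phenyl]prop-2-enoyl chloride | ClC(=O)/C=C/c1ccc(OCc2ccccc2)cc1 | intermediate
8 | (E)-1-[5-(4-{(E)-3-[4-(benzyloxy)-2-hydroxyphenyl]-3-oxoprop-1-enyl}phenoxy)-2,4-dimethoxyphenyl]-3-[4-(benzyloxy)phenyl]prop-2-en-1-one | COc1cc(OC)c(C(=O)/C=C/c2ccc(OCc3ccccc3)cc2)cc1Oc1ccc(/C=C/C(=O)c2ccc(OCc3ccccc3)cc2O)cc1 | intermediate
9 | rhuschalcone III | COc1cc(O)c(C(=O)/C=C/c2ccc(O)cc2)cc1Oc1ccc(/C=C/C(=O)c2ccc(O)cc2O)cc1 | target

Total step count: 4
Longest linear sequence: 3 steps (1 → 2 → 4)

Steps most likely to fail

Step 4. Three processes may go wrong: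
- The electron-rich ring may add in a conjugate sense to a Lewis-acid-bound enone instead of being acylated.
- A benzyl ether may ionise too early, leading to C-benzylation before the ring is deactivated.
- Ether cleavage may run on to the C-4′ methyl group.

The fallback forms the same bond without any Lewis acid, by a Stille acylation. It sets out from 3 and returns at 8.
- Bromination of 3 (NBS, MeCN, 0 °C) at the same activated position should give 4-(5-bromo-2,4-dimethoxyphenoxy)benzaldehyde F1.
- Claisen–Schmidt condensation of F1 with 4 (KOH, EtOH) should give the bromochalcone (E)-1-[4-(benzyloxy)-2-hydroxyphenyl]-3-[4-(5-bromo-2,4-dimethoxyphenoxy)phenyl]prop-2-en-1-one F2.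
- Palladium-catalysed stannylation ((Bu3Sn)2, Pd(PPh3)4, toluene, 110 °C) should give the arylstannane (E)-1-[4-(benzyloxy)-2-hydroxyphenyl]-3-{4-[2,4-dimethoxy-5-(tributylstannyl)phenoxy]phenyl}prop-2-en-1-one F3.
- Neutral coupling of F3 with 7 (Pd2(dba)3, tri(2-furyl)phosphine, toluene, 60 °C) should give 8.
- Compound 8 is then isolated and given the BCl3/pentamethylbenzene stage alone, so its temperature can be tuned separately.

Step 2. The phenoxide of 4 makes enolate formation and addition sluggish, and the product may close by oxa-Michael addition to the flavanone during long exposure or work-up. The fallback replaces the aldol logic with a Wittig olefination. It sets out from 4 and returns at 5.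
- α-Bromination of 4 (CuBr2, EtOAc/CHCl3, reflux) should give 1-[4-(benzyloxy)-2-hydroxyphenyl]-2-bromoethanone F4.
- PPh3 (toluene, rt) should give {2-[4-(benzyloxy)-2-hydroxyphenyl]-2-oxoethyl}triphenylphosphonium bromide F5.
- Aqueous Na2CO3/CH2Cl2 should give the stabilised ylide 1-[4-(benzyloxy)-2-hydroxyphenyl]-2-(triphenylphosphoranylidene)ethanone F6.
- F6 should condense with 3 (toluene, reflux) E-selectively and under neutral conditions to give 5.

Step 1. The very electron-rich phenoxide of 1 may be oxidised or degraded during prolonged heating before substitution is complete. The fallback is a Chan–Lam coupling at room temperature. It sets out from 1 and returns at 3: 1 is coupled with 4-formylphenylboronic acid (Cu(OAc)2, pyridine, 4 Å molecular sieves, CH2Cl2, air). This fallback makes no compound outside the list (F0).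

Further compounds
F1 | step 4 | 4-(5-bromo-2,4-dimethoxyphenoxy)benzaldehyde | COc1cc(OC)c(Br)cc1Oc1ccc(C=O)cc1
F2 | step 4 | (E)-1-[4-(benzyloxy)-2-hydroxyphenyl]-3-[4-(5-bromo-2,4-dimethoxyphenoxy)phenyl]prop-2-en-1-one | COc1cc(OC)c(Br)cc1Oc1ccc(/C=C/C(=O)c2ccc(OCc3ccccc3)cc2O)cc1
F3 | step 4 | (E)-1-[4-(benzyloxy)-2-hydroxyphenyl]-3-{4-[2,4-dimethoxy-5-(tributylstannyl)phenoxy]phenyl}prop-2-en-1-one | COc1cc(OC)c([Sn](CCCC)(CCCC)CCCC)cc1Oc1ccc(/C=C/C(=O)c2ccc(OCc3ccccc3)cc2O)cc1
F4 | step 2 | 1-[4-(benzyloxy)-2-hydroxyphenyl]-2-bromoethanone | O=C(CBr)c1ccc(OCc2ccccc2)cc1O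
F5 | step 2 | {2-[4-(benzyloxy)-2-hydroxyphenyl]-2-oxoethyl}triphenylphosphonium bromide | O=C(C[P+](c1ccccc1)(c1ccccc1)c1ccccc1)c1ccc(OCc2ccccc2)cc1O.[Br-]
F6 | step 2 | 1-[4-(benzyloxy)-2-hydroxyphenyl]-2-(triphenylphosphoranylidene)ethanone | O=C(C=P(c1ccccc1)(c1ccccc1)c1ccccc1)c1ccc(OCc2ccccc2)cc1O
F0 | step 1 | none | none
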